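**Retrosynthetic overview**

1. Last step: one BCl3 operation removes the 7-O-benzyl group of unit A (the 6-linked acacetin half) and the chelated 5-O-methyl group of unit B (the 8-linked half) from the assembled 6,8''-biflavone.
2. The pyranone ring of unit B is closed late by iodine/DMSO oxidative cyclisation of a 2'-hydroxychalcone. The chalcone comes from Friedel–Crafts cinnamoylation of a 2,4,6-trimethoxyphenyl ring, then chelation-controlled cleavage of the one methoxy group wedged between ketone and biaryl bond.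
3. Key disconnection: the 6–8'' biaryl bond is made not by Pd cross-coupling of a halide with a boronate but by ligand coupling at tetravalent lead. The chelated 5-OH of 7-O-benzylacacetin is arylated at C6 by 2,4,6-trimethoxyphenyllead triacetate, itself made by direct plumbation of 1,3,5-trimethoxybenzene.
4. Ring order: unit A flavone bought complete (acacetin), then the biaryl bond, then the pyranone ring of unit B.

Assumption: the target SMILES carries no stereodescriptor (no stereocentre, biaryl axis unspecified), so the compound is made as drawn and the 6–8'' axis forms without control (racemic if configurationally stable).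

**Route**

Step 1
Reactants: 1 acacetin, 5,7-dihydroxy-2-(4-methoxyphenyl)-4H-chromen-4-one
Product: 2 7-(benzyloxy)-5-hydroxy-2-(4-methoxyphenyl)-4H-chromen-4-one
Conditions: BnBr (1.05 equiv), K2CO3 (1.2 equiv), DMF, 25 °C
Reagents that add atoms: benzyl bromide, BrCc1ccccc1
Why: Williamson etherification is 7-selective because the 7-OH is the acidic, unchelated phenol while the 5-OH is locked in a hydrogen bond to the C4 carbonyl, which leaves the 5-OH as the only phenol for the lead chemistry.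

Step 2
Reactants: 3 1,3,5-trimethoxybenzene
Product: 4 (2,4,6-trimethoxyphenyl)lead triacetate
Conditions: Pb(OAc)4 (1.0 equiv), CHCl3, 25 °C, dark; crystallised free of Pb(OAc)4
Reagents that add atoms: lead tetraacetate, CC(=O)O[Pb](OC(C)=O)(OC(C)=O)OC(C)=O
Why: Direct electrophilic plumbation (SEAr) works on this very electron-rich arene, and its three ring positions are equivalent, so a single aryllead triacetate forms.

Step 3
Reactants: 2 7-(benzyloxy)-5-hydroxy-2-(4-methoxyphenyl)-4H-chromen-4-one; 4 (2,4,6-trimethoxyphenyl)lead triacetate (1.5 equiv)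
Product: 7 7-(benzyloxy)-5-hydroxy-2-(4-methoxyphenyl)-6-(2,4,6-trimethoxyphenyl)-4H-chromen-4-one, via lead aryloxide 5 (not isolated), via cyclohexadienone 6 (not isolated)
Conditions: pyridine (4 equiv), CHCl3, 60 °C
Reagents that add atoms: none
Why: Proposed new method: one acetate on tetravalent lead is exchanged for the chelated 5-phenoxide (an aromatic enol of a 1,3-dicarbonyl unit), the aryl group then passes from lead to C6, the only unsubstituted ortho carbon, by ligand coupling with loss of divalent lead, and the dienone tautomerises back to the phenol; the closest known reaction is the Pinhey ortho-arylation of hindered phenols and beta-dicarbonyl compounds with aryllead triacetates, which tolerates fully ortho-substituted partners.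

Step 4
Reactants: 7 7-(benzyloxy)-5-hydroxy-2-(4-methoxyphenyl)-6-(2,4,6-trimethoxyphenyl)-4H-chromen-4-one; 8 (2E)-3-(4-methoxyphenyl)prop-2-enoyl chloride (1.3 equiv)
Product: 9 7-(benzyloxy)-5-hydroxy-2-(4-methoxyphenyl)-6-{2,4,6-trimethoxy-3-[(2E)-3-(4-methoxyphenyl)prop-2-enoyl]phenyl}-4H-chromen-4-one
Conditions: SnCl4 (2.5 equiv), CH2Cl2, −20 to 0 °C
Reagents that add atoms: none
Why: Friedel–Crafts acylation goes to the trimethoxyphenyl ring, the only ring not deactivated by a conjugated carbonyl (unit A is further deactivated as its tin chelate), and its two free positions are equivalent, so one (E)-enone results, racemic about the now unsymmetrical biaryl axis.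

Step 5
Reactants: 9 7-(benzyloxy)-5-hydroxy-2-(4-methoxyphenyl)-6-{2,4,6-trimethoxy-3-[(2E)-3-(4-methoxyphenyl)prop-2-enoyl]phenyl}-4H-chromen-4-one
Product: 10 7-(benzyloxy)-5-hydroxy-6-{2-hydroxy-4,6-dimethoxy-3-[(2E)-3-(4-methoxyphenyl)prop-2-enoyl]phenyl}-2-(4-methoxyphenyl)-4H-chromen-4-one
Conditions: MgI2·OEt2 (3 equiv), toluene, 80 °C; aq. HCl
Reagents that add atoms: none
Why: In this chelation-controlled ether cleavage magnesium bridges the ketone oxygen and an ortho methoxy oxygen and iodide removes the methyl group by SN2; of the two ortho methoxy groups the one wedged between the acyl group and the biaryl bond is twisted out of conjugation, hence more basic and relieved of strain on cleavage, so it is the one lost, while the unchelated benzyl and methyl ethers stay.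

Step 6
Reactants: 10 7-(benzyloxy)-5-hydroxy-6-{2-hydroxy-4,6-dimethoxy-3-[(2E)-3-(4-methoxyphenyl)prop-2-enoyl]phenyl}-2-(4-methoxyphenyl)-4H-chromen-4-one
Product: 12 7-(benzyloxy)-6-[5,7-dimethoxy-2-(4-methoxyphenyl)-4-oxo-4H-chromen-8-yl]-5-hydroxy-2-(4-methoxyphenyl)-4H-chromen-4-one, via flavanone 11 (not isolated)
Conditions: I2 (10 mol %), DMSO, 130 °C
Reagents that add atoms: none
Why: In this iodine–DMSO oxidative cyclisation of a 2'-hydroxychalcone the only free ortho hydroxyl adds to the enone (oxa-Michael) to give the flavanone, which iodine dehydrogenates while DMSO reoxidises HI, so the ring oxygen is necessarily the one next to the biaryl bond and unit B is 8-linked.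

Step 7
Reactants: 12 7-(benzyloxy)-6-[5,7-dimethoxy-2-(4-methoxyphenyl)-4-oxo-4H-chromen-8-yl]-5-hydroxy-2-(4-methoxyphenyl)-4H-chromen-4-one
Product: 13 5,7-dihydroxy-6-[5-hydroxy-7-methoxy-2-(4-methoxyphenyl)-4-oxo-4H-chromen-8-yl]-2-(4-methoxyphenyl)-4H-chromen-4-one
Conditions: BCl3 (6 equiv), C6HMe5 (3 equiv), CH2Cl2, −78 to 0 °C; H2O
Reagents that add atoms: none
Why: BCl3 cleaves the benzyl ether (cation trapped by pentamethylbenzene) and, through a six-membered boron chelate with the C4'' carbonyl, the peri 5''-methyl ether, whereas the unchelated 7''- and 4'-type methyl ethers do not react at or below 0 °C, so the target's methylation pattern is revealed in one operation.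

**Compound list**

1 | acacetin, 5,7-dihydroxy-2-(4-methoxyphenyl)-4H-chromen-4-one | COc1ccc(-c2cc(=O)c3c(O)cc(O)cc3o2)cc1 | starting material
2 | 7-(benzyloxy)-5-hydroxy-2-(4-methoxyphenyl)-4H-chromen-4-one | COc1ccc(-c2cc(=O)c3c(O)cc(OCc4ccccc4)cc3o2)cc1 | intermediate
3 | 1,3,5-trimethoxybenzene | COc1cc(OC)cc(OC)c1 | starting material
4 | (2,4,6-trimethoxyphenyl)lead triacetate | COc1cc(OC)c([Pb](OC(C)=O)(OC(C)=O)OC(C)=O)c(OC)c1 | intermediate
5 | lead aryloxide, diacetoxy{[7-(benzyloxy)-2-(4-methoxyphenyl)-4-oxo-4H-chromen-5-yl]oxy}(2,4,6-trimethoxyphenyl)plumbane (not isolated) | COc1ccc(-c2cc(=O)c3c(O[Pb](OC(C)=O)(OC(C)=O)c4c(OC)cc(OC)cc4OC)cc(OCc4ccccc4)cc3o2)cc1 | intermediate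
6 | cyclohexadienone, 7-(benzyloxy)-2-(4-methoxyphenyl)-6-(2,4,6-trimethoxyphenyl)-4H-chromene-4,5(6H)-dione, racemic at C6 (not isolated) | COc1ccc(C2=CC(=O)C3=C(O2)C=C(OCc2ccccc2)C(c2c(OC)cc(OC)cc2OC)C3=O)cc1 | intermediate
7 | 7-(benzyloxy)-5-hydroxy-2-(4-methoxyphenyl)-6-(2,4,6-trimethoxyphenyl)-4H-chromen-4-one | COc1ccc(-c2cc(=O)c3c(O)c(-c4c(OC)cc(OC)cc4OC)c(OCc4ccccc4)cc3o2)cc1 | intermediate
8 | (2E)-3-(4-methoxyphenyl)prop-2-enoyl chloride | COc1ccc(/C=C/C(Cl)=O)cc1 | starting material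
9 | 7-(benzyloxy)-5-hydroxy-2-(4-methoxyphenyl)-6-{2,4,6-trimethoxy-3-[(2E)-3-(4-methoxyphenyl)prop-2-enoyl]phenyl}-4H-chromen-4-one | COc1ccc(-c2cc(=O)c3c(O)c(-c4c(OC)c(C(=O)/C=C/c5ccc(OC)cc5)c(OC)cc4OC)c(OCc4ccccc4)cc3o2)cc1 | intermediate
10 | 7-(benzyloxy)-5-hydroxy-6-{2-hydroxy-4,6-dimethoxy-3-[(2E)-3-(4-methoxyphenyl)prop-2-enoyl]phenyl}-2-(4-methoxyphenyl)-4H-chromen-4-one | COc1ccc(-c2cc(=O)c3c(O)c(-c4c(O)c(C(=O)/C=C/c5ccc(OC)cc5)c(OC)cc4OC)c(OCc4ccccc4)cc3o2)cc1 | intermediate
11 | flavanone, 7-(benzyloxy)-6-[5,7-dimethoxy-2-(4-methoxyphenyl)-4-oxo-3,4-dihydro-2H-chromen-8-yl]-5-hydroxy-2-(4-methoxyphenyl)-4H-chromen-4-one, racemic at C2'' (not isolated) | COc1ccc(-c2cc(=O)c3c(O)c(-c4c(OC)cc(OC)c5c4OC(c4ccc(OC)cc4)CC5=O)c(OCc4ccccc4)cc3o2)cc1 | intermediate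
12 | 7-(benzyloxy)-6-[5,7-dimethoxy-2-(4-methoxyphenyl)-4-oxo-4H-chromen-8-yl]-5-hydroxy-2-(4-methoxyphenyl)-4H-chromen-4-one | COc1ccc(-c2cc(=O)c3c(O)c(-c4c(OC)cc(OC)c5c(=O)cc(-c6ccc(OC)cc6)oc45)c(OCc4ccccc4)cc3o2)cc1 | intermediate
13 | 5,7-dihydroxy-6-[5-hydroxy-7-methoxy-2-(4-methoxyphenyl)-4-oxo-4H-chromen-8-yl]-2-(4-methoxyphenyl)-4H-chromen-4-one (CNP0146326.0) | COc1ccc(-c2cc(=O)c3c(O)c(-c4c(OC)cc(O)c5c(=O)cc(-c6ccc(OC)cc6)oc45)c(O)cc3o2)cc1 | target

**Step count and risks**

Total step count: 7. Longest linear sequence: 6 steps (1, 3, 4, 5, 6, 7 from acacetin); step 2 is a one-step side branch.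

Steps most likely to fail:

Step 3. The phenol is chelated and the new bond is flanked by four ortho substituents, so exchange at lead may be slow and 4 may decompose first. The fallback replaces ligand coupling by cross-coupling; it sets out from 2 and comes back at 7. Compound 2 is iodinated ortho to its free 5-OH (I2, TlOAc, CH2Cl2, 25 °C) to give 7-(benzyloxy)-5-hydroxy-6-iodo-2-(4-methoxyphenyl)-4H-chromen-4-one F1. F1 is then joined to commercial (2,4,6-trimethoxyphenyl)boronic acid by Suzuki–Miyaura coupling (Pd(OAc)2, SPhos, K3PO4, toluene–H2O, 100 °C) to give 7.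

Step 5. The wrong ortho methoxy group, or both, may be cleaved, which would misplace the ring oxygen of unit B. The fallback fixes the position of the free hydroxyl by the starting material instead of by selective ether cleavage; it sets out from 2 and comes back at 10.
- Compound 2 is iodinated as above (the same 6-iodide F1) and borylated (B2pin2, PdCl2(dppf), KOAc, dioxane, 90 °C) to 7-(benzyloxy)-5-hydroxy-2-(4-methoxyphenyl)-6-(4,4,5,5-tetramethyl-1,3,2-dioxaborolan-2-yl)-4H-chromen-4-one F2.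
- Commercial 1-(2-hydroxy-4,6-dimethoxyphenyl)ethanone is iodinated next to its only hydroxyl (I2, TlOAc, CH2Cl2) to 1-(2-hydroxy-3-iodo-4,6-dimethoxyphenyl)ethanone F3.
- Suzuki–Miyaura coupling of F2 with F3 (Pd(OAc)2, SPhos, K3PO4, toluene–H2O, 100 °C) gives 6-(3-acetyl-2-hydroxy-4,6-dimethoxyphenyl)-7-(benzyloxy)-5-hydroxy-2-(4-methoxyphenyl)-4H-chromen-4-one F4.
- Claisen–Schmidt condensation of F4 with 4-methoxybenzaldehyde (KOH, EtOH, 25 °C) gives 10.

Step 4. The cinnamoyl cation is a weak electrophile for a hindered ring, and the product enone can be attacked by a second arene. The fallback builds the enone by aldol condensation instead of bringing it in by acylation; it sets out from 7 and comes back at 9. Compound 7 is C-acetylated (Ac2O, BF3·OEt2, CH2Cl2, 0 °C) to 6-(3-acetyl-2,4,6-trimethoxyphenyl)-7-(benzyloxy)-5-hydroxy-2-(4-methoxyphenyl)-4H-chromen-4-one F5. F5 is then condensed with 4-methoxybenzaldehyde (KOH, EtOH–THF, 25 °C) to give 9.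

**Further compounds**

F1 | step 3 | 7-(benzyloxy)-5-hydroxy-6-iodo-2-(4-methoxyphenyl)-4H-chromen-4-one | COc1ccc(-c2cc(=O)c3c(O)c(I)c(OCc4ccccc4)cc3o2)cc1
F2 | step 5 | 7-(benzyloxy)-5-hydroxy-2-(4-methoxyphenyl)-6-(4,4,5,5-tetramethyl-1,3,2-dioxaborolan-2-yl)-4H-chromen-4-one | COc1ccc(-c2cc(=O)c3c(O)c(B4OC(C)(C)C(C)(C)O4)c(OCc4ccccc4)cc3o2)cc1
F3 | step 5 | 1-(2-hydroxy-3-iodo-4,6-dimethoxyphenyl)ethanone | CC(=O)c1c(O)c(I)c(OC)cc1OC
F4 | step 5 | 6-(3-acetyl-2-hydroxy-4,6-dimethoxyphenyl)-7-(benzyloxy)-5-hydroxy-2-(4-methoxyphenyl)-4H-chromen-4-one | COc1ccc(-c2cc(=O)c3c(O)c(-c4c(O)c(C(C)=O)c(OC)cc4OC)c(OCc4ccccc4)cc3o2)cc1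
F5 | step 4 | 6-(3-acetyl-2,4,6-trimethoxyphenyl)-7-(benzyloxy)-5-hydroxy-2-(4-methoxyphenyl)-4H-chromen-4-one | COc1ccc(-c2cc(=O)c3c(O)c(-c4c(OC)c(C(C)=O)c(OC)cc4OC)c(OCc4ccccc4)cc3o2)cc1
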